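**Retrosynthetic overview**

1. The strategy rests on the allylic carbinol C1 lying next to the methyl-bearing alkene carbon C10 in the cycloheptene (ring B); numbering: C1 = CH–OAc, C2 = CH2, C3 = C–CH3, C4/C5 = CH2 of the cyclopentane (ring A), C6 = C(OH)(isopropyl), C7 = fusion CH, C8 = CH–O-aroyl, C9=C10 = alkene. C1–C10 is cut to a (Z)-alkenyl iodide and an aldehyde on a trans-2,3-disubstituted ring A, joined by an intramolecular Nozaki–Hiyama–Kishi (NHK) reaction.
2. The C1–C2 aldehyde arm on quaternary C3 is carried as an allyl group and unveiled late by Lemieux–Johnson cleavage. The C8 aroate comes from Steglich esterification and the C6 carbinol from isopropylcerium addition. C6–OH stays free, because it is trans to the arm on ring A and cannot form a lactol.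
3. C7–C8 comes from an anti-selective boron aldol with (Z)-3-iodobut-2-enal. The enolate is regiodefined because it is the one delivered by copper-catalysed asymmetric conjugate methylation of 3-allylcyclopent-2-enone (sets C3) and trapped as a silyl enol ether.
4. Ring order: ring A is present from cyclopentane-1,3-dione; ring B is closed last (C1–C10), followed by C1 acetylation and phenol desilylation.

Key step: step 11

Remark on the chemistry: metal alkoxides that are only protonated on aqueous work-up are taken as the salt form of the product of their step and carry no number of their own.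

**Route**

Step 1
Reactants: 1 cyclopentane-1,3-dione
Product: 2 3-ethoxycyclopent-2-en-1-one
Conditions: EtOH, p-TsOH (cat.), toluene, reflux, Dean–Stark
Reagents that add atoms: ethanol, CCO
Why: Acid-catalysed enol ether (vinylogous ester) formation from the 1,3-dione, driven by azeotropic removal of water.

Step 2
Reactants: 2 3-ethoxycyclopent-2-en-1-one
Product: 4 3-(prop-2-en-1-yl)cyclopent-2-en-1-one, via tertiary allylic alcohol 3 (not isolated)
Conditions: allylmagnesium bromide, THF, −78 to 0 °C; then 1 M HCl (aq.), 0 °C, short contact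
Reagents that add atoms: allylmagnesium bromide, C=CC[Mg]Br; water, O
Why: Stork–Danheiser sequence, in which 1,2-addition of the Grignard reagent to the vinylogous ester and acid hydrolysis with allylic transposition should give the β-allyl enone, the brief cold acid treatment keeping the allyl double bond out of conjugation.

Step 3
Reactants: 4 3-(prop-2-en-1-yl)cyclopent-2-en-1-one
Product: 6 triethyl{[(3R)-3-methyl-3-(prop-2-en-1-yl)cyclopent-1-en-1-yl]oxy}silane, via dimethylaluminium enolate 5 (not isolated)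
Conditions: Me3Al, Cu(OTf)2 (cat.), chiral sulfonate-bearing imidazolinium salt (carbene precursor, cat., pre-treated with Ag2O), THF, −78 °C; then Et3SiOTf, −78 to 0 °C
Reagents that add atoms: trimethylaluminium, C[Al](C)C; triethylsilyl trifluoromethanesulfonate, CC[Si](CC)(CC)OS(=O)(=O)C(F)(F)F
Why: Copper-catalysed asymmetric conjugate addition of Me3Al to a β-substituted cyclopentenone should set quaternary C3 under ligand control (the ligand antipode that gives 3R is used), and O-silylation of the aluminium enolate fixes the enolate on the C7 side, which deprotonation of the ketone would not do.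

Step 4
Reactants: 7 but-2-yn-1-ol
Product: 9 (2Z)-3-iodobut-2-en-1-ol, via cyclic alkenylalanate 8 (not isolated)
Conditions: NaAlH2(OCH2CH2OMe)2, Et2O, 0 °C to rt; then I2, THF, −78 to 0 °C
Reagents that add atoms: iodine, II
Why: Hydroxyl-directed trans-hydroalumination of the propargylic alcohol puts aluminium on the distal carbon within a five-membered alanate, and iodinolysis with retention should give the Z iodide (iodine cis to CH2OH).

Step 5
Reactants: 9 (2Z)-3-iodobut-2-en-1-ol
Product: 10 (2Z)-3-iodobut-2-enal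
Conditions: MnO2 (activated, excess), CH2Cl2, rt, dark; filtered and used at once
Reagents that add atoms: none
Why: Neutral allylic alcohol oxidation with MnO2 should keep the Z geometry of the sensitive β-iodoenal.

Step 6
Reactants: 6 triethyl{[(3R)-3-methyl-3-(prop-2-en-1-yl)cyclopent-1-en-1-yl]oxy}silane; 10 (2Z)-3-iodobut-2-enal
Product: 14 (2S,3R)-2-[(1R,2Z)-1-hydroxy-3-iodobut-2-en-1-yl]-3-methyl-3-(prop-2-en-1-yl)cyclopentan-1-one, via lithium enolate 11 (not isolated), via dicyclohexylboron enolate 12 (not isolated), via boron aldolate 13 (not isolated)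
Conditions: MeLi (1.0 equiv), THF, 0 °C; (c-C6H11)2BCl, −78 °C; then 10, −78 to −20 °C; then pH 7 buffer, MeOH, H2O2, 0 °C
Reagents that add atoms: none
Why: Boron-mediated aldol reaction of the regiodefined enolate, in which the ring-locked E enolate should react through a Zimmerman–Traxler chair to give the anti relation of C7 and C8 (sets C8), the aldehyde adding to the enolate face cis to the C3 methyl and away from the longer allyl arm (sets C7), and the closed transition state favouring 1,2-addition over addition–elimination at the β-iodoenal.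

Step 7
Reactants: 14 (2S,3R)-2-[(1R,2Z)-1-hydroxy-3-iodobut-2-en-1-yl]-3-methyl-3-(prop-2-en-1-yl)cyclopentan-1-one
Product: 15 (1R,2S,3R)-2-[(1R,2Z)-1-hydroxy-3-iodobut-2-en-1-yl]-3-methyl-1-(propan-2-yl)-3-(prop-2-en-1-yl)cyclopentan-1-ol
Conditions: isopropylmagnesium chloride (excess), CeCl3 (anhydrous), THF, −78 to −40 °C; aq. NH4Cl
Reagents that add atoms: isopropylmagnesium chloride, CC(C)[Mg]Cl
Why: Organocerium (Imamoto) addition, whose low basicity should suppress enolisation, retro-aldol cleavage, β-hydride reduction and iodine–metal exchange, and which attacks the C6 carbonyl on the face opposite the C7 side chain (held on that side also in the chelate with the C8 alkoxide), setting C6 with OH cis to that side chain.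

Step 8
Reactants: 16 4-hydroxybenzoic acid
Product: 18 4-[(tert-butyldimethylsilyl)oxy]benzoic acid, via bis-silylated ester 17 (not isolated)
Conditions: TBSCl (2.5 equiv), imidazole, DMF, rt; then AcOH/THF/H2O, rt
Reagents that add atoms: tert-butyldimethylsilyl chloride, CC(C)(C)[Si](C)(C)Cl
Why: Silylation of both acidic sites followed by selective solvolysis of the labile silyl ester, which leaves the aryl silyl ether in place.

Step 9
Reactants: 15 (1R,2S,3R)-2-[(1R,2Z)-1-hydroxy-3-iodobut-2-en-1-yl]-3-methyl-1-(propan-2-yl)-3-(prop-2-en-1-yl)cyclopentan-1-ol; 18 4-[(tert-butyldimethylsilyl)oxy]benzoic acid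
Product: 19 (1R,2Z)-1-[(1S,2R,5R)-2-hydroxy-5-methyl-2-(propan-2-yl)-5-(prop-2-en-1-yl)cyclopentyl]-3-iodobut-2-en-1-yl 4-[(tert-butyldimethylsilyl)oxy]benzoate
Conditions: DCC, DMAP, CH2Cl2, 0 °C to rt
Reagents that add atoms: none
Why: Steglich esterification should acylate only the secondary allylic C8–OH, the tertiary C6–OH being too hindered to react.

Step 10
Reactants: 19 (1R,2Z)-1-[(1S,2R,5R)-2-hydroxy-5-methyl-2-(propan-2-yl)-5-(prop-2-en-1-yl)cyclopentyl]-3-iodobut-2-en-1-yl 4-[(tert-butyldimethylsilyl)oxy]benzoate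
Product: 21 (1R,2Z)-1-[(1S,2R,5R)-2-hydroxy-5-methyl-5-(2-oxoethyl)-2-(propan-2-yl)cyclopentyl]-3-iodobut-2-en-1-yl 4-[(tert-butyldimethylsilyl)oxy]benzoate, via terminal 1,2-diol 20 (not isolated)
Conditions: OsO4 (cat.), NaIO4, 2,6-lutidine, 1,4-dioxane/H2O, rt
Reagents that add atoms: osmium tetroxide (re-formed by the periodate), O=[Os](=O)(=O)=O; sodium periodate, [Na+].[O-]I(=O)(=O)=O
Why: Lemieux–Johnson oxidative cleavage, in which electrophilic OsO4 should take the monosubstituted terminal alkene in preference to the iodine-bearing trisubstituted alkene that is further deactivated by the allylic acyloxy group.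

Step 11
Reactants: 21 (1R,2Z)-1-[(1S,2R,5R)-2-hydroxy-5-methyl-5-(2-oxoethyl)-2-(propan-2-yl)cyclopentyl]-3-iodobut-2-en-1-yl 4-[(tert-butyldimethylsilyl)oxy]benzoate
Product: 23 (3R,3aS,4S,7S,8aR)-3,7-dihydroxy-6,8a-dimethyl-3-(propan-2-yl)-1,2,3,3a,4,7,8,8a-octahydroazulen-4-yl 4-[(tert-butyldimethylsilyl)oxy]benzoate, via alkenylchromium dichloride 22 (not isolated)
Conditions: CrCl2 (excess), NiCl2 (cat.), degassed DMSO/THF, rt, high dilution (about 0.005 M), slow addition of 21; aq. NH4Cl
Reagents that add atoms: none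
Why: Nozaki–Hiyama–Kishi reaction: zerovalent nickel, formed from NiCl2 by divalent chromium, inserts into the C10–I bond, the alkenyl group is handed on with retention of the Z geometry to trivalent chromium (22), and this alkenylchromium adds to the C1 aldehyde to make the C1–C10 bond. The closest known reaction type is the intramolecular NHK coupling of an iodoalkene with an aldehyde used for medium-ring closure, which is non-basic and leaves free hydroxyl groups, aryl esters and aryl silyl ethers alone. Ring B closes in a 7-exo-trig mode (the carbonyl oxygen stays outside the new ring and C9=C10 becomes endocyclic), and the Z iodide already carries the cis arrangement of C8 and C1 that a cycloheptene demands. The new stereocentre C1 is set under substrate control: in the chair-like transition state of the forming trans-fused ring the C1=O bond lies beside the C10–Cr bond, close to the alkene plane, so the alkoxide should end pseudo-equatorial, cis to the pseudo-equatorial C8 aroate and trans to the axial C3 methyl group, which is the 1S configuration (ring position 7S). The step needs attack on that one face of the aldehyde and ring closure in preference to intermolecular coupling or protodeiodination; the first is secured by the rigid trans-1,2 arrangement of the two arms on ring A and the angular methyl group, the second by high dilution, and the aldehyde has no stereocentre next to it that could be lost.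

Step 12
Reactants: 23 (3R,3aS,4S,7S,8aR)-3,7-dihydroxy-6,8a-dimethyl-3-(propan-2-yl)-1,2,3,3a,4,7,8,8a-octahydroazulen-4-yl 4-[(tert-butyldimethylsilyl)oxy]benzoate
Product: 24 (3R,3aS,4S,7S,8aR)-7-(acetyloxy)-3-hydroxy-6,8a-dimethyl-3-(propan-2-yl)-1,2,3,3a,4,7,8,8a-octahydroazulen-4-yl 4-[(tert-butyldimethylsilyl)oxy]benzoate
Conditions: Ac2O, pyridine, DMAP (cat.), CH2Cl2, 0 °C to rt
Reagents that add atoms: acetic anhydride, CC(=O)OC(C)=O
Why: DMAP-catalysed acetylation should take the secondary allylic C1–OH only, the hindered tertiary C6–OH staying free.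

Step 13
Reactants: 24 (3R,3aS,4S,7S,8aR)-7-(acetyloxy)-3-hydroxy-6,8a-dimethyl-3-(propan-2-yl)-1,2,3,3a,4,7,8,8a-octahydroazulen-4-yl 4-[(tert-butyldimethylsilyl)oxy]benzoate
Product: 25 (3R,3aS,4S,7S,8aR)-7-(acetyloxy)-3-hydroxy-6,8a-dimethyl-3-(propan-2-yl)-1,2,3,3a,4,7,8,8a-octahydroazulen-4-yl 4-hydroxybenzoate
Conditions: HF·pyridine, pyridine, THF, 0 °C to rt
Reagents that add atoms: none
Why: Fluoride-mediated cleavage of the aryl silyl ether under buffered conditions should leave the acetate, the aroate and the tertiary alcohol untouched.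

**Compound list**

1 | cyclopentane-1,3-dione | O=C1CCC(=O)C1 | starting material
2 | 3-ethoxycyclopent-2-en-1-one | CCOC1=CC(=O)CC1 | intermediate
3 | 3-ethoxy-1-(prop-2-en-1-yl)cyclopent-2-en-1-ol (racemic) | C=CCC1(O)CCC(OCC)=C1 | intermediate (not isolated)
4 | 3-(prop-2-en-1-yl)cyclopent-2-en-1-one | C=CCC1=CC(=O)CC1 | intermediate
5 | dimethyl{[(3R)-3-methyl-3-(prop-2-en-1-yl)cyclopent-1-en-1-yl]oxy}alumane | C=CC[C@@]1(C)CCC(O[Al](C)C)=C1 | intermediate (not isolated)
6 | triethyl{[(3R)-3-methyl-3-(prop-2-en-1-yl)cyclopent-1-en-1-yl]oxy}silane | C=CC[C@@]1(C)CCC(O[Si](CC)(CC)CC)=C1 | intermediate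
7 | but-2-yn-1-ol | CC#CCO | starting material
8 | sodium 2,2-bis(2-methoxyethoxy)-3-methyl-2,5-dihydro-1,2-oxaaluminol-2-uide (cyclic alkenylalanate) | CC1=CCO[Al-]1(OCCOC)OCCOC.[Na+] | intermediate (not isolated)
9 | (2Z)-3-iodobut-2-en-1-ol | OC/C=C(\I)C | intermediate
10 | (2Z)-3-iodobut-2-enal | O=C/C=C(\I)C | intermediate
11 | lithium (3R)-3-methyl-3-(prop-2-en-1-yl)cyclopent-1-en-1-olate | C=CC[C@@]1(C)CCC(O[Li])=C1 | intermediate (not isolated)
12 | dicyclohexyl{[(3R)-3-methyl-3-(prop-2-en-1-yl)cyclopent-1-en-1-yl]oxy}borane | C=CC[C@@]1(C)CCC(OB(C2CCCCC2)C2CCCCC2)=C1 | intermediate (not isolated)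
13 | (1R,2Z)-3-iodo-1-[(1S,2R)-2-methyl-5-oxo-2-(prop-2-en-1-yl)cyclopentyl]but-2-en-1-yl dicyclohexylborinate | C=CC[C@@]1(C)CCC(=O)[C@@H]1[C@@H](OB(C1CCCCC1)C1CCCCC1)/C=C(\I)C | intermediate (not isolated)
14 | (2S,3R)-2-[(1R,2Z)-1-hydroxy-3-iodobut-2-en-1-yl]-3-methyl-3-(prop-2-en-1-yl)cyclopentan-1-one | C=CC[C@@]1(C)CCC(=O)[C@@H]1[C@@H](O)/C=C(\I)C | intermediate
15 | (1R,2S,3R)-2-[(1R,2Z)-1-hydroxy-3-iodobut-2-en-1-yl]-3-methyl-1-(propan-2-yl)-3-(prop-2-en-1-yl)cyclopentan-1-ol | C=CC[C@@]1(C)CC[C@@](O)(C(C)C)[C@@H]1[C@@H](O)/C=C(\I)C | intermediate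
16 | 4-hydroxybenzoic acid | OC(=O)c1ccc(O)cc1 | starting material
17 | tert-butyldimethylsilyl 4-[(tert-butyldimethylsilyl)oxy]benzoate | CC(C)(C)[Si](C)(C)OC(=O)c1ccc(O[Si](C)(C)C(C)(C)C)cc1 | intermediate (not isolated)
18 | 4-[(tert-butyldimethylsilyl)oxy]benzoic acid | OC(=O)c1ccc(O[Si](C)(C)C(C)(C)C)cc1 | intermediate
19 | (1R,2Z)-1-[(1S,2R,5R)-2-hydroxy-5-methyl-2-(propan-2-yl)-5-(prop-2-en-1-yl)cyclopentyl]-3-iodobut-2-en-1-yl 4-[(tert-butyldimethylsilyl)oxy]benzoate | C=CC[C@@]1(C)CC[C@@](O)(C(C)C)[C@@H]1[C@@H](OC(=O)c1ccc(O[Si](C)(C)C(C)(C)C)cc1)/C=C(\I)C | intermediate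
20 | 1,2-diol from dihydroxylation of the allyl group of 19 (both configurations at the new carbinol) | OCC(O)C[C@@]1(C)CC[C@@](O)(C(C)C)[C@@H]1[C@@H](OC(=O)c1ccc(O[Si](C)(C)C(C)(C)C)cc1)/C=C(\I)C | intermediate (not isolated)
21 | (1R,2Z)-1-[(1S,2R,5R)-2-hydroxy-5-methyl-5-(2-oxoethyl)-2-(propan-2-yl)cyclopentyl]-3-iodobut-2-en-1-yl 4-[(tert-butyldimethylsilyl)oxy]benzoate | O=CC[C@@]1(C)CC[C@@](O)(C(C)C)[C@@H]1[C@@H](OC(=O)c1ccc(O[Si](C)(C)C(C)(C)C)cc1)/C=C(\I)C | intermediate
22 | alkenylchromium dichloride derived from 21 (CrCl2 in place of iodine, Z retained) | O=CC[C@@]1(C)CC[C@@](O)(C(C)C)[C@@H]1[C@@H](OC(=O)c1ccc(O[Si](C)(C)C(C)(C)C)cc1)/C=C(\[Cr](Cl)Cl)C | intermediate (not isolated)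
23 | (3R,3aS,4S,7S,8aR)-3,7-dihydroxy-6,8a-dimethyl-3-(propan-2-yl)-1,2,3,3a,4,7,8,8a-octahydroazulen-4-yl 4-[(tert-butyldimethylsilyl)oxy]benzoate | O[C@H]1C[C@@]2(C)CC[C@@](O)(C(C)C)[C@@H]2[C@@H](OC(=O)c2ccc(O[Si](C)(C)C(C)(C)C)cc2)C=C1C | intermediate
24 | (3R,3aS,4S,7S,8aR)-7-(acetyloxy)-3-hydroxy-6,8a-dimethyl-3-(propan-2-yl)-1,2,3,3a,4,7,8,8a-octahydroazulen-4-yl 4-[(tert-butyldimethylsilyl)oxy]benzoate | CC(=O)O[C@H]1C[C@@]2(C)CC[C@@](O)(C(C)C)[C@@H]2[C@@H](OC(=O)c2ccc(O[Si](C)(C)C(C)(C)C)cc2)C=C1C | intermediate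
25 | (3R,3aS,4S,7S,8aR)-7-(acetyloxy)-3-hydroxy-6,8a-dimethyl-3-(propan-2-yl)-1,2,3,3a,4,7,8,8a-octahydroazulen-4-yl 4-hydroxybenzoate | CC(=O)O[C@H]1C[C@@]2(C)CC[C@@](O)(C(C)C)[C@@H]2[C@@H](OC(=O)c2ccc(O)cc2)C=C1C | target

**Step count and risk**

Total step count: 13. Longest linear sequence: 10 steps (steps 1, 2, 3, 6, 7, 9, 10, 11, 12, 13; compounds 1 → 2 → 4 → 6 → 14 → 15 → 19 → 21 → 23 → 24 → 25).

Steps most likely to fail:

Step 11 (key ring closure). What may go wrong: attack on the other face of the C1 aldehyde, so that the pseudo-axial C1 epimer dominates, and slow closure that lets protodeiodination or intermolecular coupling compete. Fallback: setting out from 21, the closure is run as before and accepted with whatever facial outcome it gives. The C1-epimeric alcohol (3R,3aS,4S,7R,8aR)-3,7-dihydroxy-6,8a-dimethyl-3-(propan-2-yl)-1,2,3,3a,4,7,8,8a-octahydroazulen-4-yl 4-[(tert-butyldimethylsilyl)oxy]benzoate F1 is separated, and its configuration is corrected by substitution rather than by re-tuning the cyclisation. A Mitsunobu reaction with acetic acid (PPh3, diisopropyl azodicarboxylate, THF, 0 °C) should invert C1 and give the acetate directly, so the material comes back to the route at 24.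

Step 6 (aldol). What may go wrong: incomplete lithium-to-boron exchange, so that part of the addition runs through the less selective lithium enolate and the anti selectivity at C8 erodes; modest discrimination between the two enolate faces; and Z-to-E isomerisation or addition–elimination of the β-iodoenal during a slow addition to the hindered enolate. Fallback: setting out from 6 (and 7), the iodoalkene is built only after the C–C bond. But-2-yn-1-ol 7 is oxidised (MnO2, CH2Cl2) to but-2-ynal F2. The same enolate sequence (11, then 12) is run with this slim, robust aldehyde, giving the boron aldolate (1R)-1-[(1S,2R)-2-methyl-5-oxo-2-(prop-2-en-1-yl)cyclopentyl]but-2-yn-1-yl dicyclohexylborinate F3 and, after oxidative work-up, the anti aldol (2S,3R)-2-[(1R)-1-hydroxybut-2-yn-1-yl]-3-methyl-3-(prop-2-en-1-yl)cyclopentan-1-one F4. Isopropylcerium addition as in step 7 gives the propargylic diol (1R,2S,3R)-2-[(1R)-1-hydroxybut-2-yn-1-yl]-3-methyl-1-(propan-2-yl)-3-(prop-2-en-1-yl)cyclopentan-1-ol F5. Hydroxyl-directed trans-hydroalumination (NaAlH2(OCH2CH2OMe)2, THF, 0 °C) through the cyclic alkenylalanate F6 (tertiary hydroxyl drawn free) and iodinolysis (I2, −78 °C) should then give the Z iodide stereospecifically, so the route is rejoined at 15.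

Step 7 (isopropyl addition). What may go wrong: enolisation or retro-aldol cleavage of the metal aldolate, β-hydride reduction of the hindered ketone by the secondary organometallic, and attack on the wrong face of C6. Fallback: setting out from 14, the C8 hydroxyl is capped first (Et3SiOTf, 2,6-lutidine, CH2Cl2, −78 °C) to give (2S,3R)-2-{(1R,2Z)-3-iodo-1-[(triethylsilyl)oxy]but-2-en-1-yl}-3-methyl-3-(prop-2-en-1-yl)cyclopentan-1-one F7. The ketone then has no acidic hydroxyl and no aldolate to fragment. The isopropylcerium reagent (isopropylmagnesium chloride, CeCl3, THF, −78 °C) should add anti to the bulky C7 side chain to give (1R,2S,3R)-2-{(1R,2Z)-3-iodo-1-[(triethylsilyl)oxy]but-2-en-1-yl}-3-methyl-1-(propan-2-yl)-3-(prop-2-en-1-yl)cyclopentan-1-ol F8. Removal of the triethylsilyl group (HF·pyridine, THF, 0 °C) brings the material back to the route at 15.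

**Further compounds**

F1 | step 11 | (3R,3aS,4S,7R,8aR)-3,7-dihydroxy-6,8a-dimethyl-3-(propan-2-yl)-1,2,3,3a,4,7,8,8a-octahydroazulen-4-yl 4-[(tert-butyldimethylsilyl)oxy]benzoate | O[C@@H]1C[C@@]2(C)CC[C@@](O)(C(C)C)[C@@H]2[C@@H](OC(=O)c2ccc(O[Si](C)(C)C(C)(C)C)cc2)C=C1C
F2 | step 6 | but-2-ynal | CC#CC=O
F3 | step 6 | (1R)-1-[(1S,2R)-2-methyl-5-oxo-2-(prop-2-en-1-yl)cyclopentyl]but-2-yn-1-yl dicyclohexylborinate | C=CC[C@@]1(C)CCC(=O)[C@@H]1[C@@H](OB(C1CCCCC1)C1CCCCC1)C#CC
F4 | step 6 | (2S,3R)-2-[(1R)-1-hydroxybut-2-yn-1-yl]-3-methyl-3-(prop-2-en-1-yl)cyclopentan-1-one | C=CC[C@@]1(C)CCC(=O)[C@@H]1[C@@H](O)C#CC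
F5 | step 6 | (1R,2S,3R)-2-[(1R)-1-hydroxybut-2-yn-1-yl]-3-methyl-1-(propan-2-yl)-3-(prop-2-en-1-yl)cyclopentan-1-ol | C=CC[C@@]1(C)CC[C@@](O)(C(C)C)[C@@H]1[C@@H](O)C#CC
F6 | step 6 | sodium cyclic alkenylalanate from F5 (aluminium bound to the C8 oxygen and to C10) | C=CC[C@@]1(C)CC[C@@](O)(C(C)C)[C@@H]1[C@H]1O[Al-](OCCOC)(OCCOC)C(C)=C1.[Na+]
F7 | step 7 | (2S,3R)-2-{(1R,2Z)-3-iodo-1-[(triethylsilyl)oxy]but-2-en-1-yl}-3-methyl-3-(prop-2-en-1-yl)cyclopentan-1-one | C=CC[C@@]1(C)CCC(=O)[C@@H]1[C@@H](O[Si](CC)(CC)CC)/C=C(\I)C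
F8 | step 7 | (1R,2S,3R)-2-{(1R,2Z)-3-iodo-1-[(triethylsilyl)oxy]but-2-en-1-yl}-3-methyl-1-(propan-2-yl)-3-(prop-2-en-1-yl)cyclopentan-1-ol | C=CC[C@@]1(C)CC[C@@](O)(C(C)C)[C@@H]1[C@@H](O[Si](CC)(CC)CC)/C=C(\I)C
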